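**Retrosynthetic overview** (labdane numbering C1–C20; the target is the ent-labdane 4R,5S,9R,10S,13R,2′R)
1. Acid 26 comes from fluoride cleavage of a C19 2-(trimethylsilyl)ethyl ester; C8=CH2 from methylenation of a C8 ketone; the C15 ester from late acylation with (R)-2-methylbutanoic acid.
2. C4 (CH3, CO2R) comes from reductive methylation of a C3=C4 enoate made from a C4 ketone (enol triflate, alkoxycarbonylation).
3. Ring B comes from a one-flask [3+3] annulation of acrolein (C6–C7–C8) onto monocyclic silyl enol ether 10: Mukaiyama–Michael addition at C5, then carbonyl-ene closure at C9 (new bonds C5–C6 and C8–C9).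
4. Enabling feature: in 10 the enol-ether carbon C5 of ring A and the olefinic carbon C9 of the (E)-alkenyl chain both sit on quaternary C10, a skipped diene C4(OSi)=C5–C10–C9=C11 whose ends are bridged by the β-carbon and the carbonyl carbon of acrolein; the allylic C12–H feeds the ene step.
5. 10 comes from copper-catalysed asymmetric conjugate addition of an (R)-citronellol-derived alkenylalane to 3-methylcyclohex-2-enone (ring A bought, C10 set, C9–C16 delivered); ring A first, ring B in the key step; C5 and C9 are later equilibrated, C8 is erased.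

Key step: step 5

Remark: in step 4 the ligand enantiomer is the one that gives (S)-C10; the key step is expected to give epimer mixtures at C5, C8 and C9, and the SMILES show the isomer that the later equilibrations (steps 6 and 13) should favour.

Step 1
Reactants: 1 (R)-citronellol
Product: 2 benzyl (R)-citronellyl ether
Conditions: NaH, benzyl bromide, Bu4NI (cat.), THF, 0 °C → rt
Reagents that add atoms: benzyl bromide, BrCc1ccccc1
Why: Williamson etherification of the primary alkoxide installs an ether that should survive ozone, strong base, aluminium hydride and Lewis acids and is removed later in the hydrogenation of step 6, while the chiral-pool C13 centre is untouched.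

Step 2
Reactants: 2 benzyl (R)-citronellyl ether
Product: 4 (4R)-6-(benzyloxy)-4-methylhexanal, via ozonide 3 (not isolated)
Conditions: O3, CH2Cl2, −78 °C; then PPh3, −78 °C → rt
Reagents that add atoms: ozone, [O-][O+]=O
Why: Ozonolysis of the electron-rich trisubstituted alkene with reductive work-up should give the aldehyde whose carbonyl carbon is the future C9, with loss of acetone and no effect on C13.

Step 3
Reactants: 4 (4R)-6-(benzyloxy)-4-methylhexanal
Product: 6 ({[(3R)-3-methylhex-5-yn-1-yl]oxy}methyl)benzene, via alkenyl nonaflate 5 (not isolated)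
Conditions: C4F9SO2F, phosphazene base EtN=P(NMe2)2–N=P(NMe2)3, DMF, −20 °C → rt
Reagents that add atoms: none
Why: Enolisation and O-sulfonylation to the alkenyl nonaflate followed by base-induced β-elimination (aldehyde-to-alkyne conversion without change of carbon count) should turn the CH2–CHO unit into the terminal alkyne in which C9 is the terminal carbon.

Step 4
Reactants: 6 ({[(3R)-3-methylhex-5-yn-1-yl]oxy}methyl)benzene, 7 3-methylcyclohex-2-en-1-one
Product: 10 {[(3S)-3-[(1E,4R)-6-(benzyloxy)-4-methylhex-1-en-1-yl]-3-methylcyclohex-1-en-1-yl]oxy}trimethylsilane, via alkenylalane 8 (not isolated), via aluminium enolate 9 (not isolated)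
Conditions: i-Bu2AlH, hexane, 55 °C; then 7, copper thiophene-2-carboxylate Cu(O2CC4H3S) (10 mol %), Ph2PN[CH(CH3)(2-naphthyl)]2 (11 mol %), Et2O, −30 °C; then Me3SiOSO2CF3, THF, −30 → 0 °C
Reagents that add atoms: trimethylsilyl trifluoromethanesulfonate, C[Si](C)(C)OS(=O)(=O)C(F)(F)F
Why: syn-Hydroalumination gives the (E)-alkenylalane, whose copper-catalysed asymmetric conjugate addition to the β-methyl enone should create quaternary C10 under control of the chiral phosphinamine–copper catalyst, and O-silylation of the regiodefined aluminium enolate fixes the C4–C5 enol ether needed in step 5.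

Step 5
Reactants: 10 silyl enol ether, 11 acrolein
Product: 13 (4aS,5S,6S,8aS)-5-[(1E,3S)-5-(benzyloxy)-3-methylpent-1-en-1-yl]-6-hydroxy-4a-methyloctahydronaphthalen-1(2H)-one, via keto aldehyde 12 (not isolated)
Conditions: 11 (1.5 equiv), BF3·OEt2 (0.2 equiv), i-PrOH (1.1 equiv), CH2Cl2, −78 °C; then Me2AlCl (2.5 equiv), −78 → 0 °C
Reagents that add atoms: none
Why: Proposed new method: the alcohol-modified boron trifluoride Mukaiyama–Michael addition of a silyl enol ether to acrolein and the Me2AlCl-promoted intramolecular carbonyl-ene cyclisation of an unsaturated aldehyde (the citronellal-to-isopulegol reaction type) are each established, but their one-flask merger into a [3+3] annulation is proposed here; the enol-ether carbon C5 of 10 adds to the β-carbon C6 of Lewis-acid-bound acrolein while i-PrOH takes the silyl group and protonates C7 to give keto aldehyde 12, whose Me2AlCl-bound formyl carbon C8 is then attacked by the proximal olefinic carbon C9 with transfer of an allylic hydrogen from C12 to oxygen. Ring B is closed in this second event through a six-membered chair-like ene transition state (the first event is intermolecular), and loss of methane from the aluminium alkoxide makes the closure irreversible. C5 is set by approach of acrolein anti to the larger alkenyl group on C10, and C8 and C9 by the chair with equatorial oxygen and equatorial side chain; none of the three has to form cleanly, because C5 and C9 are equilibrated later through the C4 and C8 ketones and C8 becomes sp2. The step needs 1,4- rather than 1,2-addition to acrolein (alcohol-modified BF3 protocol and a hindered nucleophile), attack through C5 rather than C3 (only the C4–C5 enol ether is present after step 4) and ene closure rather than aldol closure from C3 (non-basic, proton-scavenging Me2AlCl at low temperature).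

Step 6
Reactants: 13 hydroxy ketone
Product: 14 (4aS,5S,6S,8aS)-6-hydroxy-5-[(3R)-5-hydroxy-3-methylpentyl]-4a-methyloctahydronaphthalen-1(2H)-one
Conditions: H2 (1 atm), Pd(OH)2/C, EtOH, rt; then NaOMe (0.2 equiv), MeOH, rt
Reagents that add atoms: none
Why: Heterogeneous hydrogenation should saturate the only C=C bond (C11–C12) and hydrogenolyse the benzyl ether in one operation, and the methoxide treatment equilibrates C5 through the C4 enolate towards the trans-fused decalone expected to be favoured when the ring B substituents are equatorial.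

Step 7
Reactants: 14 keto diol
Product: 15 (4aS,5S,6S,8aS)-6-[(tert-butyldimethylsilyl)oxy]-5-{(3R)-5-[(tert-butyldimethylsilyl)oxy]-3-methylpentyl}-4a-methyloctahydronaphthalen-1(2H)-one
Conditions: t-BuMe2SiCl (2.5 equiv), imidazole, DMF, 40 °C
Reagents that add atoms: tert-butyldimethylsilyl chloride, CC(C)(C)[Si](C)(C)Cl
Why: Standard silylation of both hydroxyl groups masks them against the strong base and dissolving metal of steps 8–10 and leaves the C4 ketone as the only reactive carbonyl.

Step 8
Reactants: 15 bis-silyl ketone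
Product: 17 (4aS,5S,6S,8aS)-6-[(tert-butyldimethylsilyl)oxy]-5-{(3R)-5-[(tert-butyldimethylsilyl)oxy]-3-methylpentyl}-4a-methyl-3,4,4a,5,6,7,8,8a-octahydronaphthalen-1-yl trifluoromethanesulfonate, via potassium enolate 16 (not isolated)
Conditions: KN(SiMe3)2, THF, −78 °C; then PhN(SO2CF3)2, −78 → 0 °C
Reagents that add atoms: N-phenylbis(trifluoromethanesulfonimide), O=S(=O)(N(c1ccccc1)S(=O)(=O)C(F)(F)F)C(F)(F)F
Why: Kinetic deprotonation by the bulky amide should occur at the C3 methylene and not at the hindered ring-fusion C5–H, and O-triflation of that enolate gives the C3–C4 enol triflate without disturbing C5.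

Step 9
Reactants: 17 enol triflate
Product: 18 2-(trimethylsilyl)ethyl (4aR,5S,6S,8aS)-6-[(tert-butyldimethylsilyl)oxy]-5-{(3R)-5-[(tert-butyldimethylsilyl)oxy]-3-methylpentyl}-4a-methyl-3,4,4a,5,6,7,8,8a-octahydronaphthalene-1-carboxylate
Conditions: Pd(OAc)2 (5 mol %), PPh3 (10 mol %), CO (1 atm), Me3SiCH2CH2OH, Et3N, DMF, 60 °C
Reagents that add atoms: carbon monoxide, [C-]#[O+]; 2-(trimethylsilyl)ethanol, C[Si](C)(C)CCO
Why: Palladium-catalysed alkoxycarbonylation of the enol triflate (oxidative addition to zerovalent palladium, CO insertion, alcoholysis) attaches C19 to C4 as an ester that can later be cleaved by fluoride at silicon, far from the hindered carbonyl.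

Step 10
Reactants: 18 enoate
Product: 20 2-(trimethylsilyl)ethyl (1R,4aR,5S,6S,8aS)-6-[(tert-butyldimethylsilyl)oxy]-5-{(3R)-5-[(tert-butyldimethylsilyl)oxy]-3-methylpentyl}-1,4a-dimethyldecahydronaphthalene-1-carboxylate, via lithium enolate 19 (not isolated)
Conditions: Li, NH3 (l)/THF, t-BuOH (1.0 equiv), −78 °C; then MeI, −78 → −33 °C
Reagents that add atoms: methyl iodide, CI
Why: Birch-type conjugate reduction of the enoate gives the exocyclic ester enolate regiospecifically, and methyl iodide should approach it from the equatorial face opposite the axial C20 methyl, placing the new methyl equatorial and the ester axial (cis to C20) as the target requires.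

Step 11
Reactants: 20 bis-silyl ester
Product: 21 2-(trimethylsilyl)ethyl (1R,4aR,5S,6S,8aS)-6-hydroxy-5-[(3R)-5-hydroxy-3-methylpentyl]-1,4a-dimethyldecahydronaphthalene-1-carboxylate
Conditions: HF·pyridine, pyridine, THF, 0 °C → rt
Reagents that add atoms: none
Why: Acidic fluoride should cleave both tert-butyldimethylsilyl ethers while the 2-(trimethylsilyl)ethyl ester, which needs nucleophilic fluoride, and all stereocentres remain intact.

Step 12
Reactants: 21 diol, 22 (R)-2-methylbutanoic acid
Product: 23 2-(trimethylsilyl)ethyl (1R,4aR,5S,6S,8aS)-6-hydroxy-1,4a-dimethyl-5-[(3R)-3-methyl-5-{[(2R)-2-methylbutanoyl]oxy}pentyl]decahydronaphthalene-1-carboxylate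
Conditions: 22 (1.1 equiv), N-(3-dimethylaminopropyl)-N′-ethylcarbodiimide hydrochloride, 4-(dimethylamino)pyridine (0.1 equiv), CH2Cl2, 0 °C
Reagents that add atoms: none
Why: Carbodiimide esterification (Steglich) should acylate the unhindered primary C15 hydroxyl much faster than the secondary C8 hydroxyl next to the C9 side chain, under conditions mild enough to keep the α-stereocentre of the acid.

Step 13
Reactants: 23 hydroxy diester
Product: 24 2-(trimethylsilyl)ethyl (1R,4aR,5S,8aS)-1,4a-dimethyl-5-[(3R)-3-methyl-5-{[(2R)-2-methylbutanoyl]oxy}pentyl]-6-oxodecahydronaphthalene-1-carboxylate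
Conditions: Dess–Martin periodinane, CH2Cl2, rt; then 1,8-diazabicyclo[5.4.0]undec-7-ene (0.2 equiv), CH2Cl2, rt
Reagents that add atoms: none
Why: Dess–Martin oxidation converts the C8 carbinol to the ketone without base, erasing the C8 centre, and the catalytic amidine equilibrates C9 through the ketone enol to the equatorial side chain without deprotonating the much less acidic ester α-position.

Step 14
Reactants: 24 keto diester
Product: 25 2-(trimethylsilyl)ethyl (1R,4aS,5R,8aS)-1,4a-dimethyl-6-methylidene-5-[(3R)-3-methyl-5-{[(2R)-2-methylbutanoyl]oxy}pentyl]decahydronaphthalene-1-carboxylate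
Conditions: Zn, CH2Br2, TiCl4, THF/CH2Cl2, 0 °C → rt
Reagents that add atoms: dibromomethane, BrCBr
Why: The Takai–Lombardo gem-dimetallic reagent is non-basic and selective for ketones over esters, so the hindered, enolisable C8 ketone should be methylenated without epimerising C9 or the 2-methylbutanoate centre.

Step 15
Reactants: 25 2-(trimethylsilyl)ethyl ester
Product: 26 (1R,4aS,5R,8aS)-1,4a-dimethyl-6-methylidene-5-[(3R)-3-methyl-5-{[(2R)-2-methylbutanoyl]oxy}pentyl]decahydronaphthalene-1-carboxylic acid (target)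
Conditions: Bu4NF, THF, 0 °C → rt; then dilute aqueous HCl
Reagents that add atoms: none
Why: Fluoride attack at silicon triggers β-elimination of the 2-(trimethylsilyl)ethyl ester with loss of ethene and fluorotrimethylsilane, which should free the hindered C19 acid without touching the C15 ester, the exocyclic alkene or any stereocentre.

**Compound list**
1 | (R)-citronellol, (3R)-3,7-dimethyloct-6-en-1-ol | CC(C)=CCC[C@@H](C)CCO | starting material
2 | benzyl (R)-citronellyl ether, ({[(3R)-3,7-dimethyloct-6-en-1-yl]oxy}methyl)benzene | CC(C)=CCC[C@@H](C)CCOCc1ccccc1 | intermediate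
3 | ozonide, 3-[(3R)-5-(benzyloxy)-3-methylpentyl]-5,5-dimethyl-1,2,4-trioxolane (both configurations at the ring CH) | CC1(C)OOC(CC[C@@H](C)CCOCc2ccccc2)O1 | intermediate
4 | (4R)-6-(benzyloxy)-4-methylhexanal | O=CCC[C@@H](C)CCOCc1ccccc1 | intermediate
5 | alkenyl nonaflate, (4R)-6-(benzyloxy)-4-methylhex-1-en-1-yl nonafluorobutane-1-sulfonate (E/Z) | FC(F)(F)C(F)(F)C(F)(F)C(F)(F)S(=O)(=O)OC=CC[C@@H](C)CCOCc1ccccc1 | intermediate
6 | ({[(3R)-3-methylhex-5-yn-1-yl]oxy}methyl)benzene | C#CC[C@@H](C)CCOCc1ccccc1 | intermediate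
7 | 3-methylcyclohex-2-en-1-one | CC1=CC(=O)CCC1 | starting material
8 | alkenylalane, [(1E,4R)-6-(benzyloxy)-4-methylhex-1-en-1-yl]bis(2-methylpropyl)aluminium | CC(C)C[Al](CC(C)C)/C=C/C[C@@H](C)CCOCc1ccccc1 | intermediate
9 | aluminium enolate, bis(2-methylpropyl)aluminium (3S)-3-[(1E,4R)-6-(benzyloxy)-4-methylhex-1-en-1-yl]-3-methylcyclohex-1-en-1-olate | CC(C)C[Al](CC(C)C)OC1=C[C@@](C)(CCC1)/C=C/C[C@@H](C)CCOCc1ccccc1 | intermediate
10 | {[(3S)-3-[(1E,4R)-6-(benzyloxy)-4-methylhex-1-en-1-yl]-3-methylcyclohex-1-en-1-yl]oxy}trimethylsilane | C[Si](C)(C)OC1=C[C@@](C)(CCC1)/C=C/C[C@@H](C)CCOCc1ccccc1 | intermediate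
11 | acrolein (prop-2-enal) | C=CC=O | starting material
12 | keto aldehyde, 3-{(1S,2S)-2-[(1E,4R)-6-(benzyloxy)-4-methylhex-1-en-1-yl]-2-methyl-6-oxocyclohexyl}propanal (C5 epimer with the propanal chain trans to the alkenyl group drawn) | O=CCC[C@H]2[C@@](C)(CCCC2=O)/C=C/C[C@@H](C)CCOCc1ccccc1 | intermediate
13 | (4aS,5S,6S,8aS)-5-[(1E,3S)-5-(benzyloxy)-3-methylpent-1-en-1-yl]-6-hydroxy-4a-methyloctahydronaphthalen-1(2H)-one | O[C@H]1CC[C@H]2[C@@](C)(CCCC2=O)[C@@H]1/C=C/[C@@H](C)CCOCc1ccccc1 | intermediate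
14 | (4aS,5S,6S,8aS)-6-hydroxy-5-[(3R)-5-hydroxy-3-methylpentyl]-4a-methyloctahydronaphthalen-1(2H)-one | O[C@H]1CC[C@H]2[C@@](C)(CCCC2=O)[C@@H]1CC[C@@H](C)CCO | intermediate
15 | (4aS,5S,6S,8aS)-6-[(tert-butyldimethylsilyl)oxy]-5-{(3R)-5-[(tert-butyldimethylsilyl)oxy]-3-methylpentyl}-4a-methyloctahydronaphthalen-1(2H)-one | CC(C)(C)[Si](C)(C)O[C@H]1CC[C@H]2[C@@](C)(CCCC2=O)[C@@H]1CC[C@@H](C)CCO[Si](C)(C)C(C)(C)C | intermediate
16 | potassium enolate of 15 (C3=C4), potassium (4aS,5S,6S,8aS)-6-[(tert-butyldimethylsilyl)oxy]-5-{(3R)-5-[(tert-butyldimethylsilyl)oxy]-3-methylpentyl}-4a-methyl-3,4,4a,5,6,7,8,8a-octahydronaphthalen-1-olate | CC(C)(C)[Si](C)(C)O[C@H]1CC[C@H]2[C@@](C)(CCC=C2[O-])[C@@H]1CC[C@@H](C)CCO[Si](C)(C)C(C)(C)C.[K+] | intermediate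
17 | (4aS,5S,6S,8aS)-6-[(tert-butyldimethylsilyl)oxy]-5-{(3R)-5-[(tert-butyldimethylsilyl)oxy]-3-methylpentyl}-4a-methyl-3,4,4a,5,6,7,8,8a-octahydronaphthalen-1-yl trifluoromethanesulfonate | CC(C)(C)[Si](C)(C)O[C@H]1CC[C@H]2[C@@](C)(CCC=C2OS(=O)(=O)C(F)(F)F)[C@@H]1CC[C@@H](C)CCO[Si](C)(C)C(C)(C)C | intermediate
18 | 2-(trimethylsilyl)ethyl (4aR,5S,6S,8aS)-6-[(tert-butyldimethylsilyl)oxy]-5-{(3R)-5-[(tert-butyldimethylsilyl)oxy]-3-methylpentyl}-4a-methyl-3,4,4a,5,6,7,8,8a-octahydronaphthalene-1-carboxylate | CC(C)(C)[Si](C)(C)O[C@H]1CC[C@H]2[C@@](C)(CCC=C2C(=O)OCC[Si](C)(C)C)[C@@H]1CC[C@@H](C)CCO[Si](C)(C)C(C)(C)C | intermediate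
19 | lithium ester enolate (exocyclic C4=C19 ketene acetal) from conjugate reduction of 18 | CC(C)(C)[Si](C)(C)O[C@H]1CC[C@H]2[C@@](C)(CCCC2=C([O-])OCC[Si](C)(C)C)[C@@H]1CC[C@@H](C)CCO[Si](C)(C)C(C)(C)C.[Li+] | intermediate
20 | 2-(trimethylsilyl)ethyl (1R,4aR,5S,6S,8aS)-6-[(tert-butyldimethylsilyl)oxy]-5-{(3R)-5-[(tert-butyldimethylsilyl)oxy]-3-methylpentyl}-1,4a-dimethyldecahydronaphthalene-1-carboxylate | CC(C)(C)[Si](C)(C)O[C@H]1CC[C@H]2[C@@](C)(CCC[C@@]2(C)C(=O)OCC[Si](C)(C)C)[C@@H]1CC[C@@H](C)CCO[Si](C)(C)C(C)(C)C | intermediate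
21 | 2-(trimethylsilyl)ethyl (1R,4aR,5S,6S,8aS)-6-hydroxy-5-[(3R)-5-hydroxy-3-methylpentyl]-1,4a-dimethyldecahydronaphthalene-1-carboxylate | O[C@H]1CC[C@H]2[C@@](C)(CCC[C@@]2(C)C(=O)OCC[Si](C)(C)C)[C@@H]1CC[C@@H](C)CCO | intermediate
22 | (R)-2-methylbutanoic acid | CC[C@@H](C)C(=O)O | starting material
23 | 2-(trimethylsilyl)ethyl (1R,4aR,5S,6S,8aS)-6-hydroxy-1,4a-dimethyl-5-[(3R)-3-methyl-5-{[(2R)-2-methylbutanoyl]oxy}pentyl]decahydronaphthalene-1-carboxylate | O[C@H]1CC[C@H]2[C@@](C)(CCC[C@@]2(C)C(=O)OCC[Si](C)(C)C)[C@@H]1CC[C@@H](C)CCOC(=O)[C@H](C)CC | intermediate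
24 | 2-(trimethylsilyl)ethyl (1R,4aR,5S,8aS)-1,4a-dimethyl-5-[(3R)-3-methyl-5-{[(2R)-2-methylbutanoyl]oxy}pentyl]-6-oxodecahydronaphthalene-1-carboxylate | O=C1CC[C@H]2[C@@](C)(CCC[C@@]2(C)C(=O)OCC[Si](C)(C)C)[C@@H]1CC[C@@H](C)CCOC(=O)[C@H](C)CC | intermediate
25 | 2-(trimethylsilyl)ethyl (1R,4aS,5R,8aS)-1,4a-dimethyl-6-methylidene-5-[(3R)-3-methyl-5-{[(2R)-2-methylbutanoyl]oxy}pentyl]decahydronaphthalene-1-carboxylate | C=C1CC[C@H]2[C@@](C)(CCC[C@@]2(C)C(=O)OCC[Si](C)(C)C)[C@@H]1CC[C@@H](C)CCOC(=O)[C@H](C)CC | intermediate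
26 | (1R,4aS,5R,8aS)-1,4a-dimethyl-6-methylidene-5-[(3R)-3-methyl-5-{[(2R)-2-methylbutanoyl]oxy}pentyl]decahydronaphthalene-1-carboxylic acid | C=C1CC[C@H]2[C@@](C)(CCC[C@@]2(C)C(=O)O)[C@@H]1CC[C@@H](C)CCOC(=O)[C@H](C)CC | target

**Step count and risks**
Total steps: 15. Longest linear sequence: 15 steps, from (R)-citronellol.

Steps most likely to fail:

1. Step 5 (proposed new method). What may go wrong: 1,2-addition to acrolein or its polymerisation in the first stage, or aldol closure from C3 competing with the ene closure in the second. Fallback, from 10, by known reactions: palladium-catalysed allylation of the silyl enol ether (allyl methyl carbonate, Pd2(dba)3, dppe, THF; Tsuji) should give the 2-allyl ketone F1. Hydroboration of the terminal alkene with 9-borabicyclo[3.3.1]nonane gives the B-alkyl borane F2, which is oxidised in the same flask (NaBO3) to the hydroxy ketone F3. Dess–Martin oxidation then gives keto aldehyde 12, now isolated, and Me2AlCl in CH2Cl2 closes ring B by the carbonyl-ene reaction. The route is rejoined at 13.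

2. Step 10. What may go wrong: over-reduction of the ester by the dissolving metal, protonation of the ester enolate before it is methylated, or poor facial selectivity in the alkylation. Fallback, from 18: hydrogenation of the enoate (H2, Pd/C; no other alkene is present at this stage) should give the saturated ester F4 as a mixture of C4 epimers. Deprotonation with LiN(i-Pr)2 in THF at −78 °C regenerates enolate 19 from both epimers, and methyl iodide then gives the quaternary ester. The route is rejoined at 20.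

3. Step 14. What may go wrong: slow methylenation of the hindered ketone, with enolisation at C9 or attack at the ester groups on forcing. Fallback, from 24: Me3SiCH2MgCl with CeCl3 in THF at −78 °C should add to the ketone in preference to the esters to give the β-hydroxysilane F5, and acid-induced Peterson elimination (BF3·OEt2, CH2Cl2, 0 °C) gives the exocyclic alkene. The route is rejoined at 25.

Further compounds
F1 | step 5 | (2S,3S)-3-[(1E,4R)-6-(benzyloxy)-4-methylhex-1-en-1-yl]-3-methyl-2-(prop-2-en-1-yl)cyclohexan-1-one | C=CC[C@H]2[C@@](C)(CCCC2=O)/C=C/C[C@@H](C)CCOCc1ccccc1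
F2 | step 5 | 9-{3-[(1S,2S)-2-[(1E,4R)-6-(benzyloxy)-4-methylhex-1-en-1-yl]-2-methyl-6-oxocyclohexyl]propyl}-9-borabicyclo[3.3.1]nonane | B1(CCC[C@H]3[C@@](C)(CCCC3=O)/C=C/C[C@@H](C)CCOCc4ccccc4)C2CCCC1CCC2
F3 | step 5 | (2S,3S)-3-[(1E,4R)-6-(benzyloxy)-4-methylhex-1-en-1-yl]-2-(3-hydroxypropyl)-3-methylcyclohexan-1-one | OCCC[C@H]2[C@@](C)(CCCC2=O)/C=C/C[C@@H](C)CCOCc1ccccc1
F4 | step 10 | 2-(trimethylsilyl)ethyl (1RS,4aR,5S,6S,8aR)-6-[(tert-butyldimethylsilyl)oxy]-5-{(3R)-5-[(tert-butyldimethylsilyl)oxy]-3-methylpentyl}-4a-methyldecahydronaphthalene-1-carboxylate | CC(C)(C)[Si](C)(C)O[C@H]1CC[C@H]2[C@@](C)(CCCC2C(=O)OCC[Si](C)(C)C)[C@@H]1CC[C@@H](C)CCO[Si](C)(C)C(C)(C)C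
F5 | step 14 | 2-(trimethylsilyl)ethyl (1R,4aR,5S,6RS,8aS)-6-hydroxy-1,4a-dimethyl-5-[(3R)-3-methyl-5-{[(2R)-2-methylbutanoyl]oxy}pentyl]-6-[(trimethylsilyl)methyl]decahydronaphthalene-1-carboxylate | C[Si](C)(C)CC1(O)CC[C@H]2[C@@](C)(CCC[C@@]2(C)C(=O)OCC[Si](C)(C)C)[C@@H]1CC[C@@H](C)CCOC(=O)[C@H](C)CC
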